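common to all: pre-initiator 10 mol%

| run | free monomer | remark | time |
|---|---|---|---|
| Friday's | 0.037 M | run made earlier |  |
| Tuesday's | 0.089 M | run made earlier |  |
| Monday's | 0.14 M | run made earlier |  |
| grey | 0.050 M |  | 2.5 min |
| green | 0.15 M |  | 2.5 min |

- Friday's (time / s: monomer in chains / %, free monomer / %): 10.0: 4.4, 93.3; 25.0: 15.4, 83.0; 50.0: 19.7, 78.7; 80.0: 20.6, 78.1
- Tuesday's (time / s: monomer in chains / %, free monomer / %): 10.0: 30.9, 74.0; 15.0: 44.3, 54.8; 30.0: 63.8, 34.6; 80.0: 66.7, 31.2
- Monday's (time / s: monomer in chains / %, free monomer / %): 10.0: 47.6, 51.0; 15.0: 65.6, 33.5; 30.0: 77.8, 20.1; 80.0: 78.6, 21.7

(readings scatter by 1 percentage point)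

- the average divides the monomer in chains by the number of chains begun, living and dead together
- the earlier runs do not show the number of chains; that part of a forecast is a guess

1. which of the two ends with the longer chains by the average number of monomer units in a chain (chains begun, living or dead) ("neither" if they lie within 10%) (grey / green / neither)
2. average number of monomer units in a chain (chains begun, living or dead) at the end, grey
3. average number of monomer units in a chain (chains begun, living or dead) at the end, green

- Free monomer stops at nearly one level in the earlier runs, though their charges differ: at the last reading Friday's run holds 0.0289 M, Tuesday's 0.0278 M and Monday's 0.0304 M.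
- Their mean, a reading with the scatter of those three, is 0.0290 M, and it is what you should carry: the floor, the free monomer a flask of this recipe keeps, at a charge above the floor, once it stops changing (the equilibrium monomer concentration). In such a flask the fraction of the charge left free is the floor over the charge.
- I take the rate as proportional to the distance above the floor, so that distance falls exponentially. Friday's first two readings give a half-time of 8.82 s, and 2.5 min is far longer, so I count grey and green as at rest by the end.
- The highest and lowest floors bound grey's fraction in chains at 39.2% and 44.5%.
- Length is that fraction over the fraction of chains begun. If each pre-initiator begins one chain, grey lies between 3.92 and 4.45. The readings show no chains, so a poorer start is open upward.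
- The mean floor gives me 4.20 for grey and 8.07 for green, which is twice as long, given an equal start.
- The forecast says green, with 4.2 for grey, inside that bracket, and 8.1 for green, adding: “Incomplete initiation would lengthen both”.
- The flask gives green, with 4.73 for grey and 8.85 for green.

    free monomer + initiator → living end + monomer in chains (k = 4.73 /M/s)
    free monomer + living end → monomer in chains + living end, rate k2*[living end]*[free monomer] (k = 15.6 /M/s)
    monomer in chains + living end → free monomer + living end, rate k3*[living end] as long as [monomer in chains] is above zero (k = 0.451 /s)
    2 initiator → spent initiator (k = 14.0 /M/s)
    pre-initiator ⇌ initiator (K = 3.80, k = 0.188 /s)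

- Grey has come to rest: free monomer reads 58.1% after 1.25 min, 57.8% after 2.50 min and 57.8% after 25.0 min, where the floor put it at 58.0%. Ten times the time leaves the length at 4.73 in grey and at 8.85 in green. Grey's length stands above the bracket, and its living ends are 89.2% of the pre-initiator charged.
- Take a further flask, like grey but with 0.085 M of free monomer: the floor leaves 34.1% free, and length comes to 6.59, or 7.39 if the same share of its pre-initiator ends as living ends as in grey. The computed flask holds 34% free, with length 7.28.

The numbers in the tables are calculated for substances that don't exist; noise was put on by code.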